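Theta and eta are the runs we have, and from them we forecast cedar, alder and birch, three flasks with the same charges at different temperatures, each read at 6.0 min.

| flask | Za | Zb | Ze | temperature | remark | time |
|---|---|---|---|---|---|---|
| theta | 1.5 M | 1.8 M | 0.30 M | 80 °C | run made earlier |  |
| eta | 1.5 M | 1.8 M | 0.68 M | 102 °C | run made earlier |  |
| cedar | 1.5 M | 1.80 M | 0.450 M | 70 °C |  | 6.0 min |
| alder | 1.5 M | 1.80 M | 0.450 M | 90 °C |  | 6.0 min |
| birch | 1.5 M | 1.80 M | 0.450 M | 110 °C |  | 6.0 min |

theta run (percent of the Za charged): time / min: Zf / % = 0.167: 24.8; 0.250: 31.4; 0.417: 38.4; 0.667: 44.3; 1.00: 45.1; 1.50: 46.8; 2.50: 47.0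

eta run (percent of the Za charged): time / s: Zf / % = 10.0: 35.9; 12.0: 36.2; 20.0: 39.1; 25.0: 39.5; 40.0: 39.0; 50.0: 39.4

(each reading ± 1 percentage point)



* the flask with the highest amount of Zf, in percent of the Za charged ("all alike" if they lie within 1.5 percentage points) (cedar / alder / birch / all alike)
* final Zf, as a percentage of the Za charged, in cedar
* final Zf, as a percentage of the Za charged, in alder
* final Zf, as a percentage of the Za charged, in birch

Both runs level off, at a mean of 46.9% in theta and 39.3% in eta. The first reading of each gives a time constant for the approach to that plateau: 13.3 s in theta and 4.06 s in eta. Stretched to cedar, which is colder than theta, it becomes 22.8 s, so 6.0 min holds 15.8 time constants, and we take cedar to stand at its plateau by then, with the hotter alder and birch doing the same.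

A plateau has odds, Zf over the rest of the charged Za, which we would call a selectivity factor if that rest has become other products; as read, they are 0.883 in theta and 0.646 in eta. The quantity we carry is the theta-to-eta odds ratio 0.732. For a flask at fractional distance s along the way from theta to eta:

odds = theta odds × ratio^s, and Zf = odds / (1 + odds)

Counting temperature as the distance gives s of −0.455, 0.455 and 1.36:

cedar 50.4%, alder 43.4%, birch 36.6%

The weak link is that Ze changed along with temperature between the runs. The flasks' Ze lies at 0.395 of that way. Giving Ze half of the fall averages the two distances: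

cedar 47.1%, alder 43.6%, birch 40.2%

Alder goes from 43.4% to 43.6%, and cedar leads on both lines, so we commit to cedar, and to each flask lying near or between its two values.

The forecast names cedar, with 46.3% for cedar, 43.7% for alder and 41.3% for birch, and says: “Cedar is highest either way.”

The flasks give cedar highest, with 48.7%, 43.5% and 38.9%.

    Za + Zb → Zf (k = 0.0110 /M/s, Ea = 70.0 kJ/mol)
    Za → Zc (k = 0.0130 /s, Ea = 83.0 kJ/mol)
    2 Za → Zd (k = 4.20 × 10⁻⁴ /M/s, Ea = 61.0 kJ/mol)
    Za + Ze → Zg (k = 0.00690 /M/s, Ea = 85.0 kJ/mol)
    (constants at 70 °C)

Cedar and birch fall between our two lines. From theta without its scatter, 47.3%, changing Ze alone to cedar's gives 46.1%, and changing temperature alone to cedar's gives 49.3%. For alder's charge run at 75 °C, the ratio 0.732 gives 48.7% on the temperature line and 46.2% on the shared line, and that neighbour flask stands at 47.4%.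

All runs are calculated for an exercise; noise was put on by code.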